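**Assumption:** the target SMILES has no stereocentre, and the diaryl ketone axes are not configurationally stable. The molecule is therefore achiral and "single enantiomer" does not apply. The only stereo-element in the route is the E C=N bond of hydrazone 10, which is destroyed in Step 8.

## Retrosynthetic overview
1. Target 12 comes from tetra-MOM keto-aldehyde 11 by global acetal hydrolysis.
2. Key disconnection: the ring-A aryl–C(=O) bond is traced back to a phenolic C–O bond. Compound 11 comes from N-aroylhydrazone 10 by Pb(OAc)4-induced ipso replacement of OH by aroyl, with loss of N2 and release of the CHO. This avoids the usual ArLi + ArCHO addition and benzhydrol oxidation, and it needs no late formylation or bromination.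
3. Hydrazone 10 comes from hydrazide 5 (ring B, Br already in place) and salicylaldehyde 9 (ring A, prenyl already in place).
4. Hydrazide 5 comes from orcinol (MOM, DoM/CO2, NBS, CDI/N2H4). Aldehyde 9 comes from 2,4,6-trihydroxybenzaldehyde (C-prenylation, selective bis-MOM).
5. Ring order: no carbocycle is built, since both arenes are purchased. Only transient oxadiazoline and benzodioxine rings appear, inside the key step.

## Route

**Step 1**
Reactants: 1, orcinol (5-methylbenzene-1,3-diol)
Product: 2, 1,3-bis(methoxymethoxy)-5-methylbenzene
Conditions: MOMCl (2.5 equiv), i-Pr2NEt, CH2Cl2, 0 °C → rt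
Reagents that add atoms: chloromethyl methyl ether, COCCl
Why: Williamson-type O-alkylation of both phenols installs groups that direct lithiation and are removable under mild acid.

**Step 2**
Reactants: 2
Product: 3, 2,6-bis(methoxymethoxy)-4-methylbenzoic acid
Conditions: n-BuLi (1.2 equiv), THF, 0 °C, 1 h; CO2, –78 °C → rt; citric acid to pH 4
Reagents that add atoms: carbon dioxide, O=C=O
Why: Directed ortho-metalation occurs only at the C–H flanked by both OMOM groups (cooperative direction), and carboxylation traps the aryllithium.

**Step 3**
Reactants: 3
Product: 4, 3-bromo-2,6-bis(methoxymethoxy)-4-methylbenzoic acid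
Conditions: NBS (1.0 equiv), MeCN, 0 °C → rt, dark
Reagents that add atoms: N-bromosuccinimide, O=C1CCC(=O)N1Br
Why: Electrophilic aromatic substitution at one of the two equivalent free positions (ortho/para to the OMOM groups, meta to CO2H) stops at monobromination because the first Br deactivates and crowds the ring; this parallels the clean 3-bromination of 2,6-dialkoxybenzoic acids.

**Step 4**
Reactants: 4
Product: 5, 3-bromo-2,6-bis(methoxymethoxy)-4-methylbenzohydrazide
Conditions: CDI (1.2 equiv), THF, rt → 40 °C; then added to N2H4·H2O (8 equiv), 0 °C → rt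
Reagents that add atoms: hydrazine (hydrate), NN (CDI leaves no atoms)
Why: Nucleophilic acyl substitution via the acyl imidazolide works because small, α-effect hydrazine reaches the hindered carbonyl under neutral conditions that spare MOM and ArBr, and excess hydrazine prevents diacylation.

**Step 5**
Reactants: 6, 2,4,6-trihydroxybenzaldehyde; 7, prenyl bromide (1-bromo-3-methylbut-2-ene)
Product: 8, 2,4,6-trihydroxy-3-(3-methylbut-2-en-1-yl)benzaldehyde
Conditions: KOH (1.0 equiv), H2O–MeOH, 0 °C → rt, 7 (0.9 equiv) added slowly
Reagents that add atoms: prenyl bromide, CC(C)=CCBr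
Why: The ambident acylphloroglucinol phenolate undergoes C-alkylation in protic medium, the two ring C–H sites are equivalent so only one mono-prenyl isomer forms, and sub-stoichiometric bromide limits over-alkylation.

**Step 6**
Reactants: 8
Product: 9, 2-hydroxy-4,6-bis(methoxymethoxy)-3-(3-methylbut-2-en-1-yl)benzaldehyde
Conditions: MOMCl (2.1 equiv), i-Pr2NEt (2.5 equiv), CH2Cl2, 0 °C
Reagents that add atoms: chloromethyl methyl ether, COCCl
Why: In this regioselective O-alkylation the non-chelated 4-OH reacts first, then the less hindered 6-OH, and the remaining 2-OH (flanked by prenyl and locked in a hydrogen bond to CHO) stays free, which is exactly the OH to be replaced.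

**Step 7**
Reactants: 5 and 9
Product: 10, (E)-3-bromo-N'-{[2-hydroxy-4,6-bis(methoxymethoxy)-3-(3-methylbut-2-en-1-yl)phenyl]methylidene}-2,6-bis(methoxymethoxy)-4-methylbenzohydrazide
Conditions: EtOH, cat. AcOH, 70 °C, 3 h
Reagents that add atoms: none
Why: Acylhydrazone condensation proceeds because the reacting NH2 is remote from the hindered aryl group, and the E isomer is favoured and held by the O–H···N hydrogen bond.

**Step 8 (key step)**
Reactants: 10
Product: 11, 2-[3-bromo-2,6-bis(methoxymethoxy)-4-methylbenzoyl]-4,6-bis(methoxymethoxy)-3-(3-methylbut-2-en-1-yl)benzaldehyde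
Conditions: Pb(OAc)4 (1.2 equiv), THF, 0 °C → rt, 1–2 h; filter Pb(OAc)2
Reagents that add atoms: none (both carbonyl oxygens come from the amide O and the phenol O; N2 and 2 AcOH are lost)
Why: This is the lead tetraacetate oxidative rearrangement of o-hydroxyaryl-carbonyl N-acylhydrazones to 1,2-diacylbenzenes (known for salicylaldehyde aroylhydrazones giving 2-aroylbenzaldehydes): oxidation gives the azoacetate and 2-acetoxy-Δ3-1,3,4-oxadiazoline, the only free phenol displaces acetate to form an azo-bridged 1,3-benzodioxine, N2 extrusion delivers the acyl carbon to the ipso carbon, and electrocyclic opening releases the ketone and CHO, so the tetra-ortho-substituted ketone forms intramolecularly and faster than Pb(IV) attacks the prenyl alkene, MOM ethers or ArBr.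

**Step 9**
Reactants: 11
Product: 12, Pestalone C (target)
Conditions: 3 M aq. HCl, MeOH–THF (1:1), 40 °C, dark; neutral aqueous work-up with no base
Reagents that add atoms: none
Why: Acid-catalysed acetal hydrolysis removes all four MOM groups (three are accelerated by an adjacent carbonyl) under the mild conditions routinely tolerated by o-prenylphenols, and avoiding base prevents the Cannizzaro–Tishchenko-type isomerisation of the keto-aldehyde to the phthalide.

## Compound list
1 | orcinol | Cc1cc(O)cc(O)c1 | starting material
2 | 1,3-bis(methoxymethoxy)-5-methylbenzene | Cc1cc(OCOC)cc(OCOC)c1 | intermediate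
3 | 2,6-bis(methoxymethoxy)-4-methylbenzoic acid | Cc1cc(OCOC)c(C(=O)O)c(OCOC)c1 | intermediate
4 | 3-bromo-2,6-bis(methoxymethoxy)-4-methylbenzoic acid | Cc1cc(OCOC)c(C(=O)O)c(OCOC)c1Br | intermediate
5 | 3-bromo-2,6-bis(methoxymethoxy)-4-methylbenzohydrazide | Cc1cc(OCOC)c(C(=O)NN)c(OCOC)c1Br | intermediate
6 | 2,4,6-trihydroxybenzaldehyde | O=Cc1c(O)cc(O)cc1O | starting material
7 | prenyl bromide | CC(C)=CCBr | starting material
8 | 2,4,6-trihydroxy-3-prenylbenzaldehyde | CC(C)=CCc1c(O)cc(O)c(C=O)c1O | intermediate
9 | 2-hydroxy-4,6-bis(methoxymethoxy)-3-prenylbenzaldehyde | CC(C)=CCc1c(OCOC)cc(OCOC)c(C=O)c1O | intermediate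
10 | (E)-N-aroylhydrazone of 9 with 5 | CC(C)=CCc1c(OCOC)cc(OCOC)c(/C=N/NC(=O)c2c(OCOC)cc(C)c(Br)c2OCOC)c1O | intermediate
11 | tetra-O-MOM Pestalone C | CC(C)=CCc1c(OCOC)cc(OCOC)c(C=O)c1C(=O)c1c(OCOC)cc(C)c(Br)c1OCOC | intermediate
12 | Pestalone C | CC(C)=CCc1c(O)cc(O)c(C=O)c1C(=O)c1c(O)cc(C)c(Br)c1O | target

## Summary
Total steps: 9. Longest linear sequence: 7 (1 → 2 → 3 → 4 → 5 → 10 → 11 → 12).

**Steps most likely to fail**
1. **Step 8.**
   - Risk: a di-ortho-substituted aroyl group and a prenyl-flanked ipso carbon lie outside the reported scope. Competing paths are 1,3,4-oxadiazole formation and Wessely acetoxylation of the phenol.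
   - Fallback: build ring A de novo.
     - Run a Diels–Alder/aromatisation of (3Z)-1-methoxy-7-methyl-1,3-bis(trimethylsilyloxy)octa-1,3,6-triene with methyl 4-aryl-4-(trimethylsilyloxy)but-2-ynoate. The diene comes from γ-prenylated methyl acetoacetate. The alkynoate comes from the ring-B aldehyde and lithium methyl propiolate.
     - This gives the 3-aryl-5,7-dihydroxy-4-prenylphthalide.
     - MOM-protect it, reduce with DIBAL to the lactol, dehydrate to the 1-arylisobenzofuran, and oxidise (1O2, then Me2S) to 11.
2. **Step 6 (together with Step 5).**
   - Risk: imperfect 6-OH versus 2-OH selectivity, and a modest mono-prenylation yield.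
   - Fallback: bis-MOM-protect 6 first, which gives a single product by symmetry. O-alkylate the remaining OH as the 1,1-dimethylpropargyl ether, semi-hydrogenate (Lindlar), and run the aromatic Claisen rearrangement. The prenyl group can then only arrive at C3, next to the liberated OH, giving 9 unambiguously.
3. **Step 9.**
   - Risk: acid-induced chroman formation from the o-prenylphenol, or isomerisation to the phthalide.
   - Fallback: carry an allyl group instead of prenyl through Steps 5–9, since it cannot form a tertiary cation. Convert allyl to prenyl last by cross-metathesis with 2-methyl-2-butene (Grubbs II) on the free tetraphenol.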